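**Retrosynthetic overview**

1. Numbering: ring A is the benzo ring (C4a, C5–C8, C8a), ring B the pyran (O1, C2, C3, C4), ring C the anisyl ring; Cα is the carbonyl carbon on C6, Cβ the one on ring C.
2. Feature the strategy rests on: on ring A, C5–OH and C8–OMe are para, so ring A is a 4-methoxyphenol. Its quinone monoketal has the enone C5(=O)–C4a=C8a, and the β-carbon C8a is the carbon that must carry O1, next to the side chain on C4a.
3. Disconnections: Cα=O from Cα–OH (ketol oxidation); C6–Cα from chromenol 8 plus 4-methoxyphenylglyoxal; O1–C8a from Z-diol 4 by dearomatisation, oxa-Michael closure and rearomatisation; diol 4 from 6-methoxycoumarin and two MeMgBr.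
4. Ring order: rings A and C are bought. The lactone ring of the coumarin is opened in step 1, and its oxygen ends as C5–OH, not as O1. Ring B is the only ring formed, in step 2.

Key step: step 2

Remark: the chromene numbering above is used for all intermediates, including the monocyclic ones; the target is achiral, so benzoin 11 is carried as a racemate.

**Route**

Step 1
Reactants: 1 6-methoxycoumarin; 2 methylmagnesium bromide
Product: 4 2-[(1Z)-3-hydroxy-3-methylbut-1-en-1-yl]-4-methoxyphenol, via Z-enone phenoxide 3 (not isolated)
Conditions: MeMgBr (4 equiv), THF, 0 °C to rt; sat. aq NH4Cl, 0 °C; quick filtration through Et3N-treated silica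
Reagents that add atoms: methylmagnesium bromide, C[Mg]Br
Why: Two-fold Grignard addition to the lactone carbonyl opens the pyranone to the Z-enone phenoxide 3 and then gives the tertiary carbinol; the Z geometry is that of the coumarin C3=C4 bond and is not touched, and the acid-free work-up should keep the diol from cyclodehydrating onto the phenol oxygen.

Step 2
Reactants: 4 2-[(1Z)-3-hydroxy-3-methylbut-1-en-1-yl]-4-methoxyphenol; 5 (diacetoxyiodo)benzene
Product: 8 8-methoxy-2,2-dimethyl-2H-chromen-5-ol, via quinone monoketal 6 (not isolated), via oxa-Michael adduct 7 (not isolated)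
Conditions: PhI(OAc)2 (1.0 equiv), MeOH, 0 °C; Et2O, cold aq NaHCO3 wash, concentrate; KOtBu (10 mol %), THF, −20 to 0 °C; then anhydrous CSA (30 mol %), THF/CH2Cl2, −20 °C to rt
Reagents that add atoms: methanol, CO (source of the second ketal methoxy of 6; one of the two is lost again)
Why: Proposed new method: two-electron oxidation by PhI(OAc)2 gives a phenoxonium ion that methanol traps at C8, para to the oxygen, so that quinone monoketal 6 holds the enone C5(=O)–C4a=C8a with C8a as its β-carbon; up to here this is the standard hypervalent-iodine dearomatisation of 4-methoxyphenols, and the oxidant is spent and washed out before any arene returns. With catalytic KOtBu in THF the tertiary alkoxide, held over C8a by the Z-alkene taken from the coumarin, should add in a 6-endo-trig oxa-Michael closure that forms O1–C8a and ring B (adduct 7), the chain being carried by proton transfer from the next carbinol to the dienolate. Cold anhydrous CSA should then protonate the enolate before it can revert and open the C8 ketal to an oxocarbenium ion that, from the C5 enol, is the C8a-protonated arenium ion of 8, so that loss of the C8a proton and of one methanol returns ring A with OH on C5, OMe on C8 and O1 on C8a. The closest known reaction type is the base-mediated β-addition of external O-, N-, S- and C-nucleophiles to p-quinone monoketals followed by acid-induced loss of methanol to 3-substituted 4-methoxyphenols; the intramolecular addition of a tethered tertiary alkoxide is the untested part. No stereocentre survives, since the sp3 centres C4a and C8a of 7 are erased on aromatisation. The step needs C8a to be chosen over C7 and over the C5 carbonyl: the Z tether cannot reach C7, methanol is removed before the base is added so that it cannot add there, and the 6-exo hemiketal from attack at C5 is a reversible dead end that drains into the conjugate adduct, whereas acid on 4 itself would close the phenol oxygen onto the side chain to the isomeric 6-methoxychromene, which the dearomatisation prevents.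

Step 3
Reactants: 8 8-methoxy-2,2-dimethyl-2H-chromen-5-ol; 9 4-methoxyphenylglyoxal hydrate
Product: 11 racemic 2-hydroxy-2-(5-hydroxy-8-methoxy-2,2-dimethyl-2H-chromen-6-yl)-1-(4-methoxyphenyl)ethan-1-one, via 4-methoxyphenylglyoxal 10 (not isolated)
Conditions: 9, PhMe, Dean–Stark, reflux, then cool; 8, EtMgBr (1.0 equiv), Et2O, 0 °C, solvent changed to CH2Cl2; dried glyoxal solution (1.2 equiv) added, 0 °C to rt; aq NH4Cl
Reagents that add atoms: none
Why: Ortho-specific hydroxyalkylation of a bromomagnesium phenoxide (Friedel–Crafts type, through a six-membered magnesium chelate) should deliver the aldehyde carbon of 10, more electrophilic than its aryl ketone, to C6, the only free position ortho to the C5 oxygen and also para to O1; the carbinol centre forms without control as a racemate and is erased in step 4.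

Step 4
Reactants: 11 racemic 2-hydroxy-2-(5-hydroxy-8-methoxy-2,2-dimethyl-2H-chromen-6-yl)-1-(4-methoxyphenyl)ethan-1-one
Product: 12 dielsianone [1-(5-hydroxy-8-methoxy-2,2-dimethyl-2H-chromen-6-yl)-2-(4-methoxyphenyl)ethane-1,2-dione]
Conditions: Cu(OAc)2 (10 mol %), air, MeOH, rt
Reagents that add atoms: none
Why: Copper-catalysed aerobic dehydrogenation of an α-ketol, in which divalent copper oxidises the enediol of the benzoin in two one-electron steps and air returns monovalent copper to divalent copper; the phenol of ring A has both ortho positions and the para position occupied, so oxidative phenol coupling has no site, and either ketol tautomer gives the same diketone.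

**Compound list**

1 | 6-methoxycoumarin (6-methoxy-2H-chromen-2-one) | COc1ccc2OC(=O)C=Cc2c1 | starting material
2 | methylmagnesium bromide | C[Mg]Br | starting material
3 | (3Z)-4-(2-hydroxy-5-methoxyphenyl)but-3-en-2-one (in the flask as its bromomagnesium phenoxide) | COc1ccc(O)c(/C=C\C(C)=O)c1 | intermediate
4 | 2-[(1Z)-3-hydroxy-3-methylbut-1-en-1-yl]-4-methoxyphenol | COc1ccc(O)c(/C=C\C(C)(C)O)c1 | intermediate
5 | (diacetoxyiodo)benzene | CC(=O)OI(OC(C)=O)c1ccccc1 | starting material
6 | 2-[(1Z)-3-hydroxy-3-methylbut-1-en-1-yl]-4,4-dimethoxycyclohexa-2,5-dien-1-one | COC1(OC)C=CC(=O)C(/C=C\C(C)(C)O)=C1 | intermediate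
7 | 8,8-dimethoxy-2,2-dimethyl-4a,8a-dihydro-2H-chromen-5(8H)-one (racemic; relative configuration at C4a/C8a not defined, both centres transient) | COC1(OC)C=CC(=O)C2C=CC(C)(C)OC12 | intermediate
8 | 8-methoxy-2,2-dimethyl-2H-chromen-5-ol | COc1ccc(O)c2C=CC(C)(C)Oc12 | intermediate
9 | 4-methoxyphenylglyoxal hydrate (2,2-dihydroxy-1-(4-methoxyphenyl)ethan-1-one) | COc1ccc(C(=O)C(O)O)cc1 | starting material
10 | 4-methoxyphenylglyoxal (2-(4-methoxyphenyl)-2-oxoacetaldehyde) | COc1ccc(C(=O)C=O)cc1 | intermediate
11 | racemic 2-hydroxy-2-(5-hydroxy-8-methoxy-2,2-dimethyl-2H-chromen-6-yl)-1-(4-methoxyphenyl)ethan-1-one | COc1ccc(C(=O)C(O)c2cc(OC)c3c(c2O)C=CC(C)(C)O3)cc1 | intermediate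
12 | dielsianone, 1-(5-hydroxy-8-methoxy-2,2-dimethyl-2H-chromen-6-yl)-2-(4-methoxyphenyl)ethane-1,2-dione | COc1ccc(C(=O)C(=O)c2cc(OC)c3c(c2O)C=CC(C)(C)O3)cc1 | target

**Step count**

Total: 4 steps. Longest linear sequence: 4 steps (1 → 4 → 8 → 11 → 12); the glyoxal partner 9 is bought.

**Steps most likely to fail**

Step 2 (proposed new method). The conjugate closure onto C8a may not hold against retro-addition when the enolate is acidified. The acid may also ionise the allylic tertiary C–O bond, or trigger attack at C6 of unreacted monoketal, instead of aromatising the adduct. The fallback makes the O1–C8a bond by known palladium-catalysed aryl etherification and sets out from 1. Bromination with NBS in MeCN, expected at C5 of the coumarin (ortho to the methoxy group, the carbon that becomes C8a), would give 5-bromo-6-methoxycoumarin F1; the regiochemistry would have to be confirmed before going on. MeMgBr as in step 1 would open it to 3-bromo-2-[(1Z)-3-hydroxy-3-methylbut-1-en-1-yl]-4-methoxyphenol F2. TIPSCl and imidazole in DMF would mask the phenol as (3Z)-4-{2-bromo-3-methoxy-6-[(triisopropylsilyl)oxy]phenyl}-2-methylbut-3-en-2-ol F3. Pd(OAc)2 with 2-(di-tert-butylphosphino)-1,1'-binaphthyl and Cs2CO3 in toluene at 80 °C would couple the tertiary alkoxide with the aryl bromide to give [(8-methoxy-2,2-dimethyl-2H-chromen-5-yl)oxy]triisopropylsilane F4; the alkoxide has no hydrogen on its carbinol carbon, so β-hydride elimination is excluded. Bu4NF in THF would release 8, where the fallback comes back to the route.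

Step 3. Carbon–carbon bond formation at C6 may be outrun by reversible hemiacetal formation at the phenoxide oxygen, by self-condensation of the anhydrous glyoxal, or by a second arylation of the benzylic carbinol. The fallback inverts the polarity, so that ring A carries the electrophile and the anisyl unit enters as an acyl anion (Corey–Seebach dithiane umpolung); it sets out from 8. Ortho-formylation with MgCl2, Et3N and paraformaldehyde in MeCN at reflux would give 5-hydroxy-8-methoxy-2,2-dimethyl-2H-chromene-6-carbaldehyde F5. 2-Lithio-2-(4-methoxyphenyl)-1,3-dithiane (2.2 equiv, from the commercial dithiane and n-BuLi, THF, −78 °C; the first equivalent deprotonates the phenol) would add to the aldehyde to give racemic (5-hydroxy-8-methoxy-2,2-dimethyl-2H-chromen-6-yl)[2-(4-methoxyphenyl)-1,3-dithian-2-yl]methanol F6. MeI and CaCO3 in aqueous MeCN would unmask the ketone and give 11, where the route is rejoined.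

Step 4. Dehydrogenation of the ketol may not stay ahead of oxidation of the electron-rich 4-methoxyphenol ring to a quinone with loss of the C8 methyl group, or of closure of the ketol onto the C5 hydroxyl followed by dehydration. The fallback bypasses the benzoin and reaches the diketone through a ketone whose phenol is deactivated by a hydrogen-bonded ortho acyl group; it sets out from 8. Acylation at C6 with 4-methoxyphenylacetic acid in BF3·OEt2 at 70 °C (Friedel–Crafts/Fries type) would give the deoxybenzoin 1-(5-hydroxy-8-methoxy-2,2-dimethyl-2H-chromen-6-yl)-2-(4-methoxyphenyl)ethan-1-one F7. Riley oxidation of its doubly activated methylene with SeO2 in aqueous dioxane at reflux would give 12 directly.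

**Further compounds**

F1 | step 2 | 5-bromo-6-methoxy-2H-chromen-2-one | COc1ccc2OC(=O)C=Cc2c1Br
F2 | step 2 | 3-bromo-2-[(1Z)-3-hydroxy-3-methylbut-1-en-1-yl]-4-methoxyphenol | COc1ccc(O)c(/C=C\C(C)(C)O)c1Br
F3 | step 2 | (3Z)-4-{2-bromo-3-methoxy-6-[(triisopropylsilyl)oxy]phenyl}-2-methylbut-3-en-2-ol | COc1ccc(O[Si](C(C)C)(C(C)C)C(C)C)c(/C=C\C(C)(C)O)c1Br
F4 | step 2 | [(8-methoxy-2,2-dimethyl-2H-chromen-5-yl)oxy]triisopropylsilane | COc1ccc(O[Si](C(C)C)(C(C)C)C(C)C)c2C=CC(C)(C)Oc12
F5 | step 3 | 5-hydroxy-8-methoxy-2,2-dimethyl-2H-chromene-6-carbaldehyde | COc1cc(C=O)c(O)c2C=CC(C)(C)Oc12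
F6 | step 3 | racemic (5-hydroxy-8-methoxy-2,2-dimethyl-2H-chromen-6-yl)[2-(4-methoxyphenyl)-1,3-dithian-2-yl]methanol | COc1ccc(C2(C(O)c3cc(OC)c4c(c3O)C=CC(C)(C)O4)SCCCS2)cc1
F7 | step 4 | 1-(5-hydroxy-8-methoxy-2,2-dimethyl-2H-chromen-6-yl)-2-(4-methoxyphenyl)ethan-1-one | COc1ccc(CC(=O)c2cc(OC)c3c(c2O)C=CC(C)(C)O3)cc1
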